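The tetrahydrofuran ring (O, C9, C8, C8', C9') is cut at O–C9 and C8–C8'. The cut is possible because C9 lies β to benzylic C7 and C8' lies next to benzylic C7'. With C7 as a ketone, O–C9 becomes an oxa-Michael bond and C8 an enolate carbon. With C7' masked as a vinyl CH, C8' becomes the substituted end of a π-allyl unit. One palladium-catalysed annulation of racemic butadiene monoxide with a non-enolisable, O-benzylated guaiacyl vinyl ketone thus closes the ring and makes both bonds. It sets C8' through the ligand and C8 by trans equilibration. Both carbinol centres then come from Felkin-controlled hydride reductions, which the C2 symmetry makes alike.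

Key step: step 3

Numbering: lignan numbering is used; C7/C7' are the benzylic carbons, C8/C8' the ring CH carbons, C9/C9' the ring OCH2 carbons. The target is (7S,8R,7'S,8'R), that is trans on the ring and C2-symmetric.

Assumption: the sense of induction of the (R,R)-ligand in this tethered enolate closure rests on analogy only; the absolute configuration is to be checked by Mosher ester analysis of the carbinol of step 4, and if it is opposite, the equally available (S,S)-ligand is used with nothing else changed.

Step 1
Reactants: 1 4-benzyloxy-3-methoxybenzaldehyde (O-benzylvanillin); 2 vinylmagnesium bromide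
Product: 3 rac-1-(4-benzyloxy-3-methoxyphenyl)prop-2-en-1-ol
Conditions: 2 (1.2 equiv), THF, −78 → 0 °C; aqueous work-up
Reagents that add atoms: none
Why: Grignard 1,2-addition of a vinyl nucleophile to a non-enolisable aromatic aldehyde is fast and clean, and the new carbinol centre needs no control because step 2 removes it.

Step 2
Reactants: 3 rac-1-(4-benzyloxy-3-methoxyphenyl)prop-2-en-1-ol
Product: 4 1-(4-benzyloxy-3-methoxyphenyl)prop-2-en-1-one
Conditions: activated MnO2 (15 equiv), CH2Cl2, rt; filtration through Celite, trace BHT, kept cold and used the same day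
Reagents that add atoms: none
Why: MnO2 oxidation of a doubly activated (benzylic and allylic) alcohol runs under neutral heterogeneous conditions, so the polymerisation-prone enone is obtained by mere filtration without contact with base or nucleophiles.

Step 3
Reactants: 4 1-(4-benzyloxy-3-methoxyphenyl)prop-2-en-1-one; 5 rac-butadiene monoxide (2-vinyloxirane)
Product: 7 trans-3-(4-benzyloxy-3-methoxybenzoyl)-4-vinyltetrahydrofuran (3R,4R; lignan 8R,8'R), via cis epimer 6 (not isolated)
Conditions: Pd2(dba)3·CHCl3 (2.5 mol %), (1R,2R)-N,N'-bis(2-diphenylphosphinobenzoyl)cyclohexane-1,2-diamine [(R,R)-DACH-phenyl ligand, 7.5 mol %], degassed CH2Cl2, 0 °C → rt, 5 (1.3 equiv) added over 4 h; then DBU (0.2 equiv), rt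
Reagents that add atoms: none
Why: Zerovalent palladium ionises 5 to a zwitterionic η3-allylpalladium alkoxide, the alkoxide adds to the unsubstituted β-carbon C9 of 4 (oxa-Michael addition, O–C9), and the aryl ketone enolate thus formed attacks the substituted allyl terminus (allylic alkylation, C8–C8') and returns the catalyst. The closest known reaction type is the palladium-catalysed formal [3+2] cycloaddition of vinyl epoxides with electron-poor alkenes, α,β-unsaturated ketones among them, joined to the dynamic kinetic asymmetric allylic substitution of butadiene monoxide with this ligand family. The tetrahydrofuran ring closes in a 5-exo mode (enolate double bond and remaining vinyl group both outside the new ring). C8' is controlled by the chiral ligand pocket, since the diastereomeric allyl complexes exchange faces by η3–η1–η3 isomerisation at the CH2 terminus faster than they cyclise, so both enantiomers of 5 converge. C8 is controlled thermodynamically: it is the only acidic centre, DBU moves cis epimer 6 to the less crowded trans isomer 7, and ring opening by β-elimination is slow because it is the reverse of a 5-endo closure. The step needs attack at the internal instead of the terminal allyl carbon, secured by the short O–C9–C8 tether (five- against seven-membered ring), and capture of the alkoxide by 4 ahead of epoxide oligomerisation and of allylation of the product enolate, secured by the unhindered, non-enolisable vinyl ketone and the slow addition of 5.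

Step 4
Reactants: 7 trans-3-(4-benzyloxy-3-methoxybenzoyl)-4-vinyltetrahydrofuran
Product: 8 (S)-(4-benzyloxy-3-methoxyphenyl)[(3R,4R)-4-vinyltetrahydrofuran-3-yl]methanol (7S,8R,8'R)
Conditions: LiBH(s-Bu)3 (1.2 equiv), THF, −78 °C; aqueous work-up
Reagents that add atoms: none
Why: Felkin–Anh-controlled reduction with a bulky trialkylborohydride, in which branched C8' stands perpendicular to the carbonyl plane, the C9 methylene beside the oxygen and H-8 beside the aryl group, so that hydride reaches the Re face of C7 anti to C8' and should give the 7S (7,8-syn) carbinol, while removal of the ketone also makes C8 non-enolisable, so that a later epimerisation at C8' can never lead to the enantiomer.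

Step 5
Reactants: 8 (S)-(4-benzyloxy-3-methoxyphenyl)[(3R,4R)-4-vinyltetrahydrofuran-3-yl]methanol
Product: 9 tert-butyldimethylsilyl ether of 8 (7S,8R,8'R)
Conditions: TBSOTf (1.3 equiv), 2,6-lutidine (2 equiv), CH2Cl2, −78 → 0 °C
Reagents that add atoms: tert-butyldimethylsilyl triflate, CC(C)(C)[Si](C)(C)OS(=O)(=O)C(F)(F)F
Why: Silylation of a hindered secondary alcohol with a silyl triflate and a non-nucleophilic base is reliable, and it keeps the C7 hydroxyl from closing a lactol on the coming aldehyde, from consuming the Grignard reagent and from being oxidised in step 9.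

Step 6
Reactants: 9 tert-butyldimethylsilyl ether of 8
Product: 11 (3R,4R)-4-[(S)-(4-benzyloxy-3-methoxyphenyl)(tert-butyldimethylsilyloxy)methyl]tetrahydrofuran-3-carbaldehyde, via vicinal diol 10 (not isolated)
Conditions: OsO4 (2 mol %), NaIO4 (4 equiv), 2,6-lutidine (2 equiv), dioxane/H2O 3:1, rt; used crude
Reagents that add atoms: OsO4, O=[Os](=O)(=O)=O (delivers the oxygen atoms); NaIO4, [Na+].[O-]I(=O)(=O)=O (restores them as terminal oxidant)
Why: Lemieux–Johnson cleavage, in which catalytic dihydroxylation of the only alkene and periodate scission of diol 10 remove the terminal CH2 and leave C7' as the aldehyde carbon, while the buffered medium spares the electron-rich arenes, the silyl ether and the configuration at C8'.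

Step 7
Reactants: 12 4-bromo-2-methoxyphenol; 13 benzyl bromide
Product: 14 1-benzyloxy-4-bromo-2-methoxybenzene
Conditions: K2CO3 (1.5 equiv), DMF, rt
Reagents that add atoms: none
Why: Williamson ether synthesis of a phenoxide with a primary benzylic bromide has no competing pathway on this substrate.

Step 8
Reactants: 11 (3R,4R)-4-[(S)-(4-benzyloxy-3-methoxyphenyl)(tert-butyldimethylsilyloxy)methyl]tetrahydrofuran-3-carbaldehyde; 14 1-benzyloxy-4-bromo-2-methoxybenzene
Product: 16 {(3R,4R)-4-[(S)-(4-benzyloxy-3-methoxyphenyl)(tert-butyldimethylsilyloxy)methyl]tetrahydrofuran-3-yl}(4-benzyloxy-3-methoxyphenyl)methanol (both C7' epimers), via arylmagnesium bromide 15 (not isolated)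
Conditions: 14 (1.5 equiv), Mg, cat. I2, THF, 50 °C; then 11, THF, −78 → −20 °C; aqueous work-up
Reagents that add atoms: none
Why: Grignard addition of the aryl nucleophile to the aliphatic aldehyde forms the C7'–aryl bond at low temperature faster than C8' can enolise, and the epimer composition at C7' (Felkin–Anh delivery of the aryl group should favour the unwanted 7'R carbinol) is irrelevant because step 9 erases this centre.

Step 9
Reactants: 16 C7'-epimeric carbinols
Product: 17 {(3R,4R)-4-[(S)-(4-benzyloxy-3-methoxyphenyl)(tert-butyldimethylsilyloxy)methyl]tetrahydrofuran-3-yl}(4-benzyloxy-3-methoxyphenyl)methanone (7S,8R,8'R)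
Conditions: Dess–Martin periodinane (1.3 equiv), CH2Cl2, 0 °C → rt
Reagents that add atoms: none
Why: Dess–Martin oxidation turns both carbinol epimers into one aryl ketone under mild conditions that leave the silyl ether, the benzyl ethers and the trans-configured C8' untouched.

Step 10
Reactants: 17 silyloxy ketone
Product: 18 (S)-{(3R,4R)-4-[(S)-(4-benzyloxy-3-methoxyphenyl)(tert-butyldimethylsilyloxy)methyl]tetrahydrofuran-3-yl}(4-benzyloxy-3-methoxyphenyl)methanol (7S,8R,7'S,8'R)
Conditions: LiBH(s-Bu)3 (1.5 equiv), THF, −78 → −40 °C; aqueous work-up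
Reagents that add atoms: none
Why: Second Felkin–Anh reduction, now with C8 and its large silyloxybenzyl substituent as the perpendicular group, so that the bulky hydride again attacks the Re face and should give the 7'S carbinol, the C2-symmetric skeleton making this the same stereochemical problem as in step 4 and making any silyl shift between O7 and O7' degenerate.

Step 11
Reactants: 18 monosilylated diol
Product: 19 (1S,1'S)-[(3R,4R)-tetrahydrofuran-3,4-diyl]bis[(4-benzyloxy-3-methoxyphenyl)methanol]
Conditions: TBAF (1.5 equiv), THF, 0 °C → rt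
Reagents that add atoms: none
Why: Fluoride-induced silyl ether cleavage, driven by the strong Si–F bond, runs without acid, as the easily ionised electron-rich benzylic alcohols require.

Step 12
Reactants: 19 bis(benzyl ether) diol
Product: 20 (1S,1'S)-[(3R,4R)-tetrahydrofuran-3,4-diyl]bis[(4-hydroxy-3-methoxyphenyl)methanol], the target (7S,8R,7'S,8'R)
Conditions: H2 (1 atm), 10% Pd/C, EtOAc, rt, stopped at full conversion
Reagents that add atoms: none
Why: Catalytic hydrogenolysis cleaves the two aryl benzyl ethers much faster than the secondary benzylic C–O bonds in a neutral, acid-free medium, so that the free bisphenol should form with all four stereocentres untouched.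

Compound list
1 | 4-benzyloxy-3-methoxybenzaldehyde | COc1cc(C=O)ccc1OCc1ccccc1 | starting material
2 | vinylmagnesium bromide | C=C[Mg]Br | starting material
3 | rac-1-(4-benzyloxy-3-methoxyphenyl)prop-2-en-1-ol | COc1cc(C(O)C=C)ccc1OCc1ccccc1 | intermediate
4 | 1-(4-benzyloxy-3-methoxyphenyl)prop-2-en-1-one | COc1cc(C(=O)C=C)ccc1OCc1ccccc1 | intermediate
5 | rac-butadiene monoxide | C=CC1CO1 | starting material
6 | cis-3-(4-benzyloxy-3-methoxybenzoyl)-4-vinyltetrahydrofuran (3S,4R) | COc1cc(C(=O)[C@@H]2COC[C@@H]2C=C)ccc1OCc1ccccc1 | intermediate (not isolated)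
7 | trans-3-(4-benzyloxy-3-methoxybenzoyl)-4-vinyltetrahydrofuran (3R,4R) | COc1cc(C(=O)[C@H]2COC[C@@H]2C=C)ccc1OCc1ccccc1 | intermediate
8 | (S)-(4-benzyloxy-3-methoxyphenyl)[(3R,4R)-4-vinyltetrahydrofuran-3-yl]methanol | COc1cc([C@@H](O)[C@H]2COC[C@@H]2C=C)ccc1OCc1ccccc1 | intermediate
9 | tert-butyldimethylsilyl ether of 8 | COc1cc([C@@H](O[Si](C)(C)C(C)(C)C)[C@H]2COC[C@@H]2C=C)ccc1OCc1ccccc1 | intermediate
10 | 1-{(3R,4R)-4-[(S)-(4-benzyloxy-3-methoxyphenyl)(tert-butyldimethylsilyloxy)methyl]tetrahydrofuran-3-yl}ethane-1,2-diol, both carbinol epimers | COc1cc([C@@H](O[Si](C)(C)C(C)(C)C)[C@H]2COC[C@@H]2C(O)CO)ccc1OCc1ccccc1 | intermediate (not isolated)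
11 | (3R,4R)-4-[(S)-(4-benzyloxy-3-methoxyphenyl)(tert-butyldimethylsilyloxy)methyl]tetrahydrofuran-3-carbaldehyde | COc1cc([C@@H](O[Si](C)(C)C(C)(C)C)[C@H]2COC[C@@H]2C=O)ccc1OCc1ccccc1 | intermediate
12 | 4-bromo-2-methoxyphenol | COc1cc(Br)ccc1O | starting material
13 | benzyl bromide | BrCc1ccccc1 | starting material
14 | 1-benzyloxy-4-bromo-2-methoxybenzene | COc1cc(Br)ccc1OCc1ccccc1 | intermediate
15 | (4-benzyloxy-3-methoxyphenyl)magnesium bromide | COc1cc([Mg]Br)ccc1OCc1ccccc1 | intermediate (not isolated)
16 | 7-O-silyl 7'-carbinol, both C7' epimers (7S,8R,8'R) | COc1cc([C@@H](O[Si](C)(C)C(C)(C)C)[C@H]2COC[C@@H]2C(O)c2ccc(OCc3ccccc3)c(OC)c2)ccc1OCc1ccccc1 | intermediate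
17 | 7-O-silyl 7'-ketone (7S,8R,8'R) | COc1cc([C@@H](O[Si](C)(C)C(C)(C)C)[C@H]2COC[C@@H]2C(=O)c2ccc(OCc3ccccc3)c(OC)c2)ccc1OCc1ccccc1 | intermediate
18 | 7-O-silyl 7'S-carbinol (7S,8R,7'S,8'R) | COc1cc([C@@H](O[Si](C)(C)C(C)(C)C)[C@H]2COC[C@@H]2[C@H](O)c2ccc(OCc3ccccc3)c(OC)c2)ccc1OCc1ccccc1 | intermediate
19 | (1S,1'S)-[(3R,4R)-tetrahydrofuran-3,4-diyl]bis[(4-benzyloxy-3-methoxyphenyl)methanol] | COc1cc([C@@H](O)[C@H]2COC[C@@H]2[C@H](O)c2ccc(OCc3ccccc3)c(OC)c2)ccc1OCc1ccccc1 | intermediate
20 | (1S,1'S)-[(3R,4R)-tetrahydrofuran-3,4-diyl]bis[(4-hydroxy-3-methoxyphenyl)methanol] | COc1cc([C@@H](O)[C@H]2COC[C@@H]2[C@H](O)c2ccc(O)c(OC)c2)ccc1O | target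

Total step count: 12. Longest linear sequence: 11 (steps 1–6 and 8–12; step 7 is a one-step side branch).

Steps most likely to fail

1. Step 3.
- What may go wrong: capture of the allylpalladium alkoxide by a singly activated acceptor may be slow. Polymerisation of the enone, oligomerisation or isomerisation of the epoxide and allylation of the product enolate may then take over. Facial discrimination in the ring closure may also be poor.
- Fallback (sets out from 1, comes back at 9): the ring is not made by annulation but taken from a butenolide.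
- Rhodium-catalysed asymmetric 1,4-addition of Hayashi–Miyaura type to commercial furan-2(5H)-one gives (S)-4-vinyldihydrofuran-2(3H)-one F1, which carries C8'. The conditions are [Rh(cod)2]PF6, (S)-BINAP (sense by analogy with cyclic enones), potassium vinyltrifluoroborate, toluene/H2O.
- Its potassium enolate (KN(SiMe3)2, THF, −78 °C) adds to aldehyde 1 anti to the vinyl group and is expected to favour the 7,8-syn carbinol. This gives the trans aldol lactone F2.
- Silylation (TBSOTf, 2,6-lutidine) gives the silyl ether lactone F3, and LiBH4 (THF/MeOH) gives the 1,4-diol F4.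
- Mitsunobu cyclodehydration (PPh3, DIAD, THF) of the two primary hydroxyl groups closes the tetrahydrofuran ring to 9.

2. Step 4.
- What may go wrong: facial selectivity may be poor, because the vinyl group on C8' is small and lies on the ring face opposite to the carbonyl group. The Felkin bias may therefore be weak.
- Fallback (sets out from 7, comes back at 8): the control element is moved from the substrate to a chiral catalyst. A Corey–Bakshi–Shibata reduction is used, with Me-CBS oxazaborolidine (enantiomer chosen for the 7S configuration) and catecholborane in toluene at −78 °C.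
- Catecholborane is chosen because it does not hydroborate the vinyl group at this temperature.
- With the aryl group as the large substituent, this catalyst enantiomer delivers hydride to the Re face (7S), matched with the substrate bias. No new compound arises (F0).

3. Step 12.
- What may go wrong: over-reduction, that is hydrogenolysis of the benzylic C–OH bonds that the para oxygen activates, during debenzylation.
- Fallback (sets out from 17, comes back at 20): the benzyl ethers are removed earlier, while C7' is still a carbonyl carbon and O7 is silylated. No free benzylic alcohol then meets the catalyst.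
- H2, Pd/C, EtOAc gives the bisphenol ketone F5, and TBSCl, imidazole, DMF gives the tris-silyl ketone F6.
- LiBH(s-Bu)3 as in step 10 gives the tris-silyl carbinol F7. TBAF buffered with AcOH in THF then removes all three silyl groups in one operation to give 20.

Further compounds
F1 | step 3 | (S)-4-vinyldihydrofuran-2(3H)-one | O=C1C[C@@H](C=C)CO1
F2 | step 3 | (3S,4R)-3-[(S)-(4-benzyloxy-3-methoxyphenyl)(hydroxy)methyl]-4-vinyldihydrofuran-2(3H)-one | COc1cc([C@@H](O)[C@H]2C(=O)OC[C@@H]2C=C)ccc1OCc1ccccc1
F3 | step 3 | tert-butyldimethylsilyl ether of F2 | COc1cc([C@@H](O[Si](C)(C)C(C)(C)C)[C@H]2C(=O)OC[C@@H]2C=C)ccc1OCc1ccccc1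
F4 | step 3 | (2R,3R)-2-[(S)-(4-benzyloxy-3-methoxyphenyl)(tert-butyldimethylsilyloxy)methyl]-3-vinylbutane-1,4-diol | COc1cc([C@@H](O[Si](C)(C)C(C)(C)C)[C@@H](CO)[C@H](CO)C=C)ccc1OCc1ccccc1
F0 | step 4 | none | none
F5 | step 12 | bisphenol of ketone 17 (7S,8R,8'R) | COc1cc([C@@H](O[Si](C)(C)C(C)(C)C)[C@H]2COC[C@@H]2C(=O)c2ccc(O)c(OC)c2)ccc1O
F6 | step 12 | 4,4',7-tris-O-(tert-butyldimethylsilyl) 7'-ketone (7S,8R,8'R) | COc1cc([C@@H](O[Si](C)(C)C(C)(C)C)[C@H]2COC[C@@H]2C(=O)c2ccc(O[Si](C)(C)C(C)(C)C)c(OC)c2)ccc1O[Si](C)(C)C(C)(C)C
F7 | step 12 | 4,4',7-tris-O-(tert-butyldimethylsilyl) 7'S-carbinol (7S,8R,7'S,8'R) | COc1cc([C@@H](O[Si](C)(C)C(C)(C)C)[C@H]2COC[C@@H]2[C@H](O)c2ccc(O[Si](C)(C)C(C)(C)C)c(OC)c2)ccc1O[Si](C)(C)C(C)(C)C
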